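Percent of the substrate charged was my unit, and the flask in question held 0.12 M of c(substrate) and was to be read at 30 min.

the same everywhere: gas 6.3 mM (held)
- epsilon: substrate 0.12 M; the very flask that is asked about, followed so far
- theta: substrate 0.060 M; run made earlier
- flask: substrate 0.12 M; time 30 min

| run | time / min | product / % | intermediate E / % |
|---|---|---|---|
| epsilon | 0.833 | 28.1 | 0.5 |
| epsilon | 2.50 | 77.5 | 1.2 |
| epsilon | 4.00 | 87.4 | 3.4 |
| epsilon | 6.00 | 89.2 | 4.1 |
| epsilon | 10.0 | 88.8 | 5.7 |
| epsilon | 12.0 | 89.1 | 6.5 |
| epsilon | 15.0 | 89.0 | 6.8 |
| theta | 1.50 | 58.6 | 1.0 |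
| theta | 2.50 | 78.6 | 1.3 |
| theta | 4.00 | 86.3 | 2.6 |
| theta | 6.00 | 88.0 | 4.9 |
| theta | 10.0 | 88.4 | 6.3 |
| theta | 15.0 | 88.4 | 6.5 |
| theta | 20.0 | 88.2 | 7.4 |

(each reading ± 0.3 percentage points)

* product at 30 min, in percent of the substrate charged
* intermediate E at 30 min, in percent of the substrate charged

- amounts and yields of product count crystals too
- given per volume of solution although it is solid: crystals
- at the start none of partner is dissolved
- the analysis behind the earlier runs scatters by 0.3 percentage points, standard deviation
- reactions considered so far: crystals <-> product; gas <-> partner; intermediate B -> product; partner + intermediate B -> intermediate D; partner + intermediate A <-> intermediate B; substrate <-> intermediate A; intermediate B <-> intermediate C; intermediate D <-> intermediate E; intermediate C -> product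

In the epsilon run, product read 89.2 % at 6.00 min and 89.0 % at 15.0 min, a difference of 0.2 percentage points against a scatter of 0.3 points, so on that plateau I divided product by the rest of the charge, and time dropped out of the ratio. The last epsilon reading gave 8.09; I took this as the selectivity factor S, the product formed per unit of charge not found as product. The theta run, at 0.060 M, read lower, 7.47. If the plateau held, S put the epsilon flask at 89.0 % product, with intermediate E below the remaining 11.0 %.

The forecast said 89 % product (88.4 % to 89.6 %) and 7.8 % intermediate E (7 % to 8.9 %), holding that “Once intermediate B has gone, nothing in the scheme consumes or feeds product”.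

The flask gave 89.1 % product, inside the forecast's range, and 6.83 % intermediate E, lower than that range's low end.

    crystals ⇌ product, rate k1*(cs1 - [product]) while solid is left; crystals form when [product] > cs1 (solubility = 2.90 mM, k = 1.70 s⁻¹)
    gas ⇌ partner, rate k2*(csat - [partner]) (kL = 0.830 s⁻¹)
    intermediate B → product (k = 0.00400 s⁻¹)
    partner + intermediate B → intermediate D (k = 1.30 L mol⁻¹ s⁻¹)
    partner + intermediate A ⇌ intermediate B (K = 1500 L mol⁻¹, k = 37.0 L mol⁻¹ s⁻¹)
    substrate ⇌ intermediate A (K = 0.390, k = 0.120 s⁻¹)
    intermediate B ⇌ intermediate C (K = 2.20, k = 0.400 s⁻¹)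
    intermediate D ⇌ intermediate E (K = 1.70, k = 0.00220 s⁻¹)
    intermediate C → product (k = 0.0270 s⁻¹)

Left until 300 min, the flask read 89.1 % product and 6.84 % intermediate E, so it had come to rest by the asked time, with 0 % of the substrate left. Its S was 8.17, beside my 8.09.

For the neighbour charged with 0.030 M, I carried theta's lower S, which gave 88.2 % product. That neighbour gave 87.7 %, with 7.70 % intermediate E.

The earlier runs and the new flask come from a simulation on assumed constants; the scatter is artificial.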